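## Retrosynthetic overview

1. The C2–C1′ bond between ring C and ring B is cut first. A retro enantioselective 1,4-arylation takes the (2S)-flavanone back to a flat 4H-chromen-4-one and (4-hydroxy-3-methoxyphenyl)boronic acid. The only stereocentre and the only fragment union fall in this one step.
2. The enabling feature is the O1–C2=C3–C4=O vinylogous ester of the pyranone ring C, in which C2 is the β-carbon of a cyclic enone. Acetyl groups on O5 and O7 of ring A damp the donation of these oxygens into C4=O and block the O5/O4 peri chelation site.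
3. The C6–CMe2 bond is cut next by a retro aromatic Claisen rearrangement to the O5-prenyl ether. C4a is blocked, so O5 can only deliver to C6. Trapping the freed O5 as its acetate supplies the second activating group without an extra step.
4. No ring is built. Rings A and C are bought together as 5,7-dihydroxychromone and ring B as the boronic acid. Ring C only passes from pyranone to dihydropyranone in the key step.

Key step: step 4

Assumption: 5,7-dihydroxychromone, prenol and (4-hydroxy-3-methoxyphenyl)boronic acid are taken as catalogue chemicals, and the stereodescriptor of the given SMILES corresponds to (2S).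

## Route

Step 1
Reactants: 1 5,7-dihydroxy-4H-chromen-4-one
Product: 2 5-hydroxy-4-oxo-4H-chromen-7-yl acetate
Conditions: Ac2O (1.05 equiv), pyridine, 0 °C → rt
Reagents that add atoms: acetic anhydride, CC(=O)OC(C)=O
Why: Selective O-acylation should occur at O7 only, because the 5-OH is locked in a hydrogen bond to the C4 carbonyl and is far less nucleophilic than the free, more acidic 7-OH.

Step 2
Reactants: 2 5-hydroxy-4-oxo-4H-chromen-7-yl acetate; 3 3-methylbut-2-en-1-ol (prenol)
Product: 4 5-[(3-methylbut-2-en-1-yl)oxy]-4-oxo-4H-chromen-7-yl acetate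
Conditions: PPh3 (1.4 equiv), DIAD (1.4 equiv), THF, 0 °C → rt
Reagents that add atoms: none
Why: In this Mitsunobu etherification the only remaining acidic O–H (the chelated 5-OH) displaces the activated primary allylic alcohol by SN2 under neutral conditions that leave the aryl acetate untouched, a reaction type known for 7-O-acyl-5-hydroxyflavonoids.

Step 3
Reactants: 4 5-[(3-methylbut-2-en-1-yl)oxy]-4-oxo-4H-chromen-7-yl acetate
Product: 7 6-(2-methylbut-3-en-2-yl)-4-oxo-4H-chromene-5,7-diyl diacetate, via Claisen dienone 5 (not isolated), via free 5-phenol 6 (not isolated)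
Conditions: Ac2O (solvent), NaOAc (2 equiv), reflux (ca. 140 °C), Ar
Reagents that add atoms: acetic anhydride, CC(=O)OC(C)=O
Why: In this aromatic Claisen rearrangement with acylative trapping the suprafacial [3,3] shift from O5 can only end at C6 because C4a is quaternary, it turns the prenyl ether into the 1,1-dimethylallyl group, the transient racemic C6 stereocentre of 5 vanishes on acetate-assisted enolisation to 6, and acetylation of O5 fixes the ortho product before a Cope shift to C8 can compete.

Step 4
Reactants: 7 6-(2-methylbut-3-en-2-yl)-4-oxo-4H-chromene-5,7-diyl diacetate; 8 (4-hydroxy-3-methoxyphenyl)boronic acid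
Product: 9 (2S)-2-(4-hydroxy-3-methoxyphenyl)-6-(2-methylbut-3-en-2-yl)-4-oxochromane-5,7-diyl diacetate
Conditions: [Rh(OH)(cod)]2 (1.5 mol %), (S)-MeO-F12-BIPHEP [(S)-6,6′-dimethoxybiphenyl-2,2′-diylbis(bis(3,4,5-trifluorophenyl)phosphine), 3.3 mol %], 8 (2.5 equiv, in portions), toluene/H2O 10:1, 25 °C, no base
Reagents that add atoms: none
Why: In the Hayashi–Miyaura mechanism the hydroxo-rhodium(I) bisphosphine complex transmetalates with 8, the aryl–Rh species binds the C2=C3 bond of 7 and inserts so that the aryl group goes to C2, and water hydrolyses the resulting oxa-π-allyl rhodium enolate to the ketone and regenerates Rh–OH. The closest known reaction type is the rhodium-catalysed asymmetric 1,4-addition of arylboronic acids to chromones, which is established with electron-poor biaryl bisphosphines and with chiral dienes, also on 5,7-dioxygenated chromones. No ring is closed; ring C only passes from the planar pyranone to the dihydropyranone. C2 is set by the ligand alone: the C2-symmetric (S)-biaryl leaves open the quadrant in which the enone offers its C2 Re face (O1 > C3 > H), the same spatial sense in which (S)-biaryl bisphosphines give (S)-3-arylcyclohexanones, so (2S) is expected, and the mirror-image ligand is at hand should the sense be opposite. The step needs acceptor reactivity and chemoselectivity: the two O-acetyl groups make the doubly oxygenated chromone a better acceptor and prevent an acetylacetonate-like O5/O4 chelate that would tie up rhodium, the vinyl group on the quaternary carbon is unactivated, hindered and has no allylic hydrogen so that it should neither insert nor isomerise, and the hindered C4 ketone of 9 should resist 1,2-addition. Base-free conditions at room temperature keep the acetates in place and avoid the retro-oxa-Michael opening of 9 that would racemise C2.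

Step 5
Reactants: 9 (2S)-2-(4-hydroxy-3-methoxyphenyl)-6-(2-methylbut-3-en-2-yl)-4-oxochromane-5,7-diyl diacetate
Product: 10 (2S)-5,7-dihydroxy-2-(4-hydroxy-3-methoxyphenyl)-6-(2-methylbut-3-en-2-yl)chroman-4-one
Conditions: HCl (1.25 M in MeOH), 0 → 30 °C
Reagents that add atoms: none
Why: Acid-catalysed transesterification should remove both aryl acetates without touching C2, because flavanones lose configuration mainly by base-induced ring opening, and the monosubstituted alkene should not be protonated at this acidity.

## Compound list

1 | 5,7-dihydroxy-4H-chromen-4-one | O=c1ccoc2cc(O)cc(O)c12 | starting material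
2 | 5-hydroxy-4-oxo-4H-chromen-7-yl acetate | CC(=O)Oc1cc(O)c2c(=O)ccoc2c1 | intermediate
3 | 3-methylbut-2-en-1-ol (prenol) | CC(C)=CCO | starting material
4 | 5-[(3-methylbut-2-en-1-yl)oxy]-4-oxo-4H-chromen-7-yl acetate | CC(=O)Oc1cc(OCC=C(C)C)c2c(=O)ccoc2c1 | intermediate
5 | 6-(2-methylbut-3-en-2-yl)-4,5-dioxo-5,6-dihydro-4H-chromen-7-yl acetate (racemic Claisen dienone, not isolated) | CC(=O)OC1=CC2=C(C(=O)C=CO2)C(=O)C1C(C)(C)C=C | intermediate
6 | 5-hydroxy-6-(2-methylbut-3-en-2-yl)-4-oxo-4H-chromen-7-yl acetate (not isolated) | CC(=O)Oc1cc2occc(=O)c2c(O)c1C(C)(C)C=C | intermediate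
7 | 6-(2-methylbut-3-en-2-yl)-4-oxo-4H-chromene-5,7-diyl diacetate | CC(=O)Oc1cc2occc(=O)c2c(OC(C)=O)c1C(C)(C)C=C | intermediate
8 | (4-hydroxy-3-methoxyphenyl)boronic acid | COc1cc(B(O)O)ccc1O | starting material
9 | (2S)-2-(4-hydroxy-3-methoxyphenyl)-6-(2-methylbut-3-en-2-yl)-4-oxochromane-5,7-diyl diacetate | C=CC(C)(C)c1c(OC(C)=O)cc2c(c1OC(C)=O)C(=O)C[C@@H](c1ccc(O)c(OC)c1)O2 | intermediate
10 | (2S)-5,7-dihydroxy-2-(4-hydroxy-3-methoxyphenyl)-6-(2-methylbut-3-en-2-yl)chroman-4-one | C=CC(C)(C)c1c(O)cc2c(c1O)C(=O)C[C@@H](c1ccc(O)c(OC)c1)O2 | target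

## Step count

Total step count: 5. Longest linear sequence: 5 (1 → 2 → 4 → 7 → 9 → 10).

## Steps most likely to fail

**Step 4.** Insertion into the still electron-rich pyranone may be slower than protodeboronation of the electron-rich boronic acid. Hydrolytic loss of the 5-acetate would also unmask a peri-hydroxyketone that sequesters rhodium.

The fallback sets out from 4 and returns at 10. It reverses the order of arylation and rearrangement and changes the metal. Compound 4 has an alkylated O5 and no terminal alkene. It is arylated with 8 under cationic Pd(II) catalysis (Pd(OCOCF3)2, t-BuPyOx in the enantiomer that serves the 2S series, NH4PF6, H2O, ClCH2CH2Cl, 60 °C). This should give (2S)-2-(4-hydroxy-3-methoxyphenyl)-5-[(3-methylbut-2-en-1-yl)oxy]-4-oxochroman-7-yl acetate F1. A Eu(fod)3-catalysed Claisen rearrangement (CHCl3, 60–70 °C), a reaction type known for 5-O-prenylflavanones, should then give (2S)-5-hydroxy-2-(4-hydroxy-3-methoxyphenyl)-6-(2-methylbut-3-en-2-yl)-4-oxochroman-7-yl acetate F2. Methanolic HCl as in step 5 leads to 10.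

**Step 3.** The dienone may undergo an onward Cope shift to C8 (para-Claisen–Cope course), or the prenyl group may be lost thermally before rearrangement.

The fallback sets out from 4 and returns at 7. The rearrangement is moved from thermal activation to Lewis acid catalysis on a substrate with a free O7–H. Catalytic K2CO3 in MeOH removes the acetate to give 7-hydroxy-5-[(3-methylbut-2-en-1-yl)oxy]-4H-chromen-4-one F3. Eu(fod)3 (10 mol %) in toluene at 80 °C should give 5,7-dihydroxy-6-(2-methylbut-3-en-2-yl)-4H-chromen-4-one F4. Here the dienone is a 2-substituted cyclic 1,3-dicarbonyl tautomer, which should aromatise by fast proton transfer at a temperature where the ortho product does not revert. Ac2O, DMAP and pyridine convert F4 into 7.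

**Step 5.** The hindered 5-acetate may resist cleavage long enough for the pyranone ring to open reversibly. This would erode the configuration at C2 and could move ring closure to the other ortho oxygen. A flanking phenol could also add to the vinyl group under acid.

The fallback sets out from 7 and returns at 10. The acyl groups are exchanged for silyl groups before the stereocentre exists. K2CO3 in MeOH converts the achiral 7 into the diol F4. TBSOTf and 2,6-lutidine in CH2Cl2 give 5,7-bis[(tert-butyldimethylsilyl)oxy]-6-(2-methylbut-3-en-2-yl)-4H-chromen-4-one F5. The rhodium-catalysed arylation with 8 as in step 4 should give (2S)-5,7-bis[(tert-butyldimethylsilyl)oxy]-2-(4-hydroxy-3-methoxyphenyl)-6-(2-methylbut-3-en-2-yl)chroman-4-one F6. Et3N·3HF in THF (0 °C → rt), a non-basic and only weakly acidic fluoride source, releases 10.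

## Further compounds

F1 | step 4 | (2S)-2-(4-hydroxy-3-methoxyphenyl)-5-[(3-methylbut-2-en-1-yl)oxy]-4-oxochroman-7-yl acetate | c1c(OC(C)=O)cc2c(c1OCC=C(C)C)C(=O)C[C@@H](c1ccc(O)c(OC)c1)O2
F2 | step 4 | (2S)-5-hydroxy-2-(4-hydroxy-3-methoxyphenyl)-6-(2-methylbut-3-en-2-yl)-4-oxochroman-7-yl acetate | C=CC(C)(C)c1c(OC(C)=O)cc2c(c1O)C(=O)C[C@@H](c1ccc(O)c(OC)c1)O2
F3 | step 3 | 7-hydroxy-5-[(3-methylbut-2-en-1-yl)oxy]-4H-chromen-4-one | Oc1cc(OCC=C(C)C)c2c(=O)ccoc2c1
F4 | step 3 | 5,7-dihydroxy-6-(2-methylbut-3-en-2-yl)-4H-chromen-4-one | Oc1cc2occc(=O)c2c(O)c1C(C)(C)C=C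
F5 | step 5 | 5,7-bis[(tert-butyldimethylsilyl)oxy]-6-(2-methylbut-3-en-2-yl)-4H-chromen-4-one | CC(C)(C)[Si](C)(C)Oc1cc2occc(=O)c2c(O[Si](C)(C)C(C)(C)C)c1C(C)(C)C=C
F6 | step 5 | (2S)-5,7-bis[(tert-butyldimethylsilyl)oxy]-2-(4-hydroxy-3-methoxyphenyl)-6-(2-methylbut-3-en-2-yl)chroman-4-one | C=CC(C)(C)c1c(O[Si](C)(C)C(C)(C)C)cc2c(c1O[Si](C)(C)C(C)(C)C)C(=O)C[C@@H](c1ccc(O)c(OC)c1)O2
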